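The leftover is what we watch when we repeat this run: the substrate, both hands together, and the partner not yet used up by product, set against each other in a logarithm.

the same everywhere: partner 0.125 M; free catalyst 1.2 mM; impurity 0.24 mM

| flask | left-handed substrate | right-handed substrate | remark | time |
|---|---|---|---|---|
| Thursday's | 0.070 M | 0.070 M | run made earlier |  |
| Wednesday's | 0.11 M | 0.11 M | run made earlier |  |
| flask | 0.050 M | 0.050 M |  | 2.5 h |

| run | time / min | left-handed product / % | right-handed product / % |
|---|---|---|---|
| Thursday's | 15.0 | 9.5 | 6.1 |
| Thursday's | 30.0 | 14.4 | 6.7 |
| Thursday's | 50.0 | 22.1 | 12.9 |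
| Thursday's | 60.0 | 22.5 | 12.9 |
| Thursday's | 80.0 | 25.6 | 17.0 |
| Thursday's | 90.0 | 28.7 | 16.1 |
| Wednesday's | 6.00 | 4.4 | 3.6 |
| Wednesday's | 20.0 | 10.5 | 6.1 |
| Wednesday's | 30.0 | 15.7 | 8.1 |
| Wednesday's | 50.0 | 18.6 | 11.9 |
| Wednesday's | 60.0 | 20.3 | 13.1 |
| Wednesday's | 90.0 | 24.7 | 12.9 |

(standard deviation of a reading: 1 percentage point)

- left-handed product and right-handed product together, in percent of the left-handed substrate and right-handed substrate charged together, at 2.5 h
- excess of left-handed product over right-handed product in the product at 2.5 h
- whether the exchange between left-handed substrate and right-handed substrate keeps pace with the reaction: how far the product's excess at 2.5 h gets from its value without exchange to its value with instant exchange (above 80% keeps pace, below 20% hardly takes part, else lags behind)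

- free catalyst is single-handed; left-handed substrate and right-handed substrate are mirror images of each other, charged as a racemate, each of them at the stated concentration
- an excess is below zero if the other one leads

We call exposure the natural logarithm of the fraction of partner left over the fraction of substrate left, both reckoned from the product formed as if each product took one partner and one substrate and nothing else took either, divided by the partner charge minus the substrate charge. For a step first order in each of the two, this integrated second-order form grows as rate constant times time, whatever the charges.

The ladder starts at the fast end. Wednesday's run reaches 0.720 M⁻¹ by 6.00 min, which with partner held at its charge is a pseudo-first-order time of 66.7 min. From 60.0 min to 90.0 min, Thursday's run climbs from 4.53 M⁻¹ to 6.83 M⁻¹, and Wednesday's from 5.05 M⁻¹ to 6.45 M⁻¹. Their mean gives a time of 130 min, twice the early one, so the pace has dropped early.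

The exchange we can place loosely. Thursday's product excess reads 21.8% at 15.0 min and 28.1% at 90.0 min, but the first of these rests on readings of 9.5% and 6.1%, each good to 1 percentage point, so these readings do not tell no exchange from instant exchange, and lagging behind stays a guess of ours.

Carrying the late pace on to 2.5 h, we reckon the exposure at the asked time at 10.3 M⁻¹. For this flask that means 59.6% product.

The forecast, lower than our figure, says 58% (51% to 65%) and an excess of 23% (17% to 28%), and on the exchange “I guess it lags behind, with low confidence”.

The flask gives 59.2% and an excess of 24.1%, and the exchange lags behind, getting 68% of the way.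

    partner + free catalyst + left-handed substrate → free catalyst + left-handed product (k = 8540 M⁻² h⁻¹)
    partner + free catalyst + right-handed substrate → free catalyst + right-handed product (k = 4880 M⁻² h⁻¹)
    free catalyst + impurity → spent catalyst B (k = 21100 M⁻¹ h⁻¹)
    partner + free catalyst → spent catalyst A (k = 2.40 M⁻¹ h⁻¹)
    partner ⇌ dormant form (K = 0.270, k = 1.28 h⁻¹)
    left-handed substrate ⇌ right-handed substrate (k = 1.21 h⁻¹)

Read back from its yield in the same way, the flask's exposure at 2.5 h is 10.2 M⁻¹, close to our 10.3 M⁻¹. The neighbouring flask, charged with 0.031 M of partner, has partner as its limiting reagent. The same exposure gives it 18.6% product. It actually reaches 20.2%, more than that reckoning, with 27% of its partner left.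

(The readings stem from a simulated flask for an exercise.)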